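**Plan**

- Retrosynthesis: the six O‑methyl bonds are cut last. The C3–ring B bond is cut back to a C3 carboxylic acid. The C3–C3a bond is cut by reversing a 1,2‑shift of ring C, which expands the dihydrofuran to a 2‑aryl‑2H‑chromene. The C2–ring A bond is then cut back to a chromone, which comes from dihydroresveratrol trimethyl ether.
- Enabling feature: O1–C2(ring A)–C3–C3a is the O1–C2–C3 unit of a flavene with the fused benzene attached one carbon early. C3a lies between C4–O and C7a–O1, so the ipso carbon of ring C has two ortho oxygen donors and should migrate readily from chromene C4 to chromene C3.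
- Forward order: bibenzyl (rings C and D), acetyl group between the two oxygens, pyranone ring, ring A by conjugate addition, flav‑3‑ene, ring contraction to the dihydrofuran carrying a C3 acetal, acid, ring B by decarboxylative coupling, global demethylation.
- Stereochemistry: C2 (S) is set by rhodium‑catalysed asymmetric 1,4‑addition and carried through. C3 is set trans to ring A by anti addition and invertive aryl shift, and again, after decarboxylation, by coupling on the face anti to ring A.

Key step: step 8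

Remark: compounds up to 13 are named with chromene numbering (O1, C2, C3, C4, C4a, C8a); from 14 on, benzofuran numbering is used (chromene C4a becomes C3a, chromene C4 becomes the exocyclic carbon on C3).
Remark (assumption): the (S)‑configured bisphosphine (S)‑MeO‑F12‑BIPHEP, 2,2'‑bis[bis(3,4,5‑trifluorophenyl)phosphino]‑6,6'‑dimethoxybiphenyl, is assumed to give (2S)‑10 by analogy with the sense of (S)‑BINAP in additions to cyclohexenone; if the opposite sense is found, the (R)‑ligand is used.
Remark: the C4 configuration drawn for 11 and 13 is that of the expected major isomer; it is erased in 12 and 14, so the epimers need not be separated.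

**Route**

Step 1
Reactants: 1 resveratrol trimethyl ether, (E)‑1,3‑dimethoxy‑5‑[2‑(4‑methoxyphenyl)ethenyl]benzene
Product: 2 dihydroresveratrol trimethyl ether (1,3‑dimethoxy‑5‑[2‑(4‑methoxyphenyl)ethyl]benzene)
Conditions: H2 (1 atm), 10% Pd/C, EtOAc, rt
Reagents that add atoms: none
Why: Heterogeneous catalytic hydrogenation saturates only the stilbene alkene; the aryl methyl ethers are inert and no stereocentre is formed.

Step 2
Reactants: 2 dihydroresveratrol trimethyl ether
Product: 5 acetophenone 1‑{2,6‑dimethoxy‑4‑[2‑(4‑methoxyphenyl)ethyl]phenyl}ethan‑1‑one, via aryllithium 3 (not isolated), via lithium hemiaminal adduct 4 (not isolated)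
Conditions: n‑BuLi, THF, 0 °C to rt; then MeC(O)N(OMe)Me, −78 °C to rt; 1 M HCl quench
Reagents that add atoms: N‑methoxy‑N‑methylacetamide, CC(=O)N(C)OC
Why: Directed ortho‑metalation takes place between the two methoxy groups of the resorcinol ring, which is more activated than the anisole ring or the benzylic CH2 groups, and the Weinreb amide acylates the aryllithium only once because the chelated tetrahedral adduct survives until the acidic quench.

Step 3
Reactants: 5 acetophenone
Product: 6 hydroxyacetophenone 1‑{2‑hydroxy‑6‑methoxy‑4‑[2‑(4‑methoxyphenyl)ethyl]phenyl}ethan‑1‑one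
Conditions: BCl3 (1.1 equiv), CH2Cl2, −78 to 0 °C; aqueous work‑up
Reagents that add atoms: none
Why: Chelation‑controlled ether cleavage, in which BCl3 is held between the ketone oxygen and one flanking methoxy group, so that exactly one of the two equivalent ortho methyl ethers is cleaved and the remote ring D ether is untouched.

Step 4
Reactants: 6 hydroxyacetophenone
Product: 8 chromone 5‑methoxy‑7‑[2‑(4‑methoxyphenyl)ethyl]‑4H‑chromen‑4‑one, via enaminone 7 (not isolated)
Conditions: Me2NCH(OMe)2, toluene, 100 °C; then conc. HCl, CH2Cl2, 40 °C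
Reagents that add atoms: N,N‑dimethylformamide dimethyl acetal, COC(OC)N(C)C
Why: Enaminone route to chromones, in which condensation of the methyl ketone with the amide acetal is followed by acid‑promoted conjugate addition of the phenol and loss of dimethylamine (6‑endo‑trig addition–elimination).

Step 5
Reactants: 8 chromone; 9 2,4‑dimethoxyphenylboronic acid
Product: 10 flavanone (2S)‑2‑(2,4‑dimethoxyphenyl)‑5‑methoxy‑7‑[2‑(4‑methoxyphenyl)ethyl]‑2,3‑dihydro‑4H‑chromen‑4‑one
Conditions: 9 (3 equiv, in portions), [Rh(OH)((S)‑MeO‑F12‑BIPHEP)]2 (2.5 mol%), toluene/H2O, 40 °C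
Reagents that add atoms: none
Why: Hayashi–Miyaura asymmetric 1,4‑addition, in which the aryl–rhodium species inserts the chromone C2=C3 bond on the face selected by the electron‑poor atropisomeric bisphosphine and hydrolysis of the rhodium enolate releases the (2S)‑flavanone; the base‑free hydroxo complex avoids retro‑oxa‑Michael racemisation.

Step 6
Reactants: 10 flavanone
Product: 11 flavan‑4‑ol (2S,4S)‑2‑(2,4‑dimethoxyphenyl)‑5‑methoxy‑7‑[2‑(4‑methoxyphenyl)ethyl]‑3,4‑dihydro‑2H‑chromen‑4‑ol (2,4‑cis)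
Conditions: NaBH4, THF/MeOH, 0 °C
Reagents that add atoms: none
Why: Borohydride reduction of the aryl ketone, expected to give mainly the 2,4‑cis alcohol by axial hydride delivery; the C4 configuration is irrelevant because this carbon becomes trigonal in step 7, and the low temperature suppresses base‑induced ring opening before reduction.

Step 7
Reactants: 11 flavan‑4‑ol
Product: 12 chromene (2S)‑2‑(2,4‑dimethoxyphenyl)‑5‑methoxy‑7‑[2‑(4‑methoxyphenyl)ethyl]‑2H‑chromene
Conditions: Burgess reagent (MeO2CN–SO2NEt3 inner salt), toluene, 50 °C, dark; used promptly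
Reagents that add atoms: none
Why: Burgess dehydration, in which the sulfamate ester eliminates by a syn pathway with a C3 hydrogen under neutral conditions, avoiding the acid‑induced disproportionation and C2 ionisation to which electron‑rich flav‑3‑enes are prone, so C2 is untouched.

Step 8
Reactants: 12 chromene
Product: 14 acetal (2S,3S)‑2‑(2,4‑dimethoxyphenyl)‑3‑(dimethoxymethyl)‑4‑methoxy‑6‑[2‑(4‑methoxyphenyl)ethyl]‑2,3‑dihydro‑1‑benzofuran (2,3‑trans), via iodane adduct 13 (not isolated)
Conditions: PhI(OH)OTs (1.2 equiv), MeOH, −20 to 0 °C; NaHCO3 quench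
Reagents that add atoms: methanol, CO
Why: The electrophilic trivalent iodine reagent adds to C3 of the electron‑rich styrene‑type alkene on the face opposite the C2 aryl group and methanol traps the C4 benzylic cation, giving adduct 13 in which the phenyl‑λ3‑iodanyl group is an exceptionally good leaving group. Because iodine is trans to the equatorial C2 aryl group it is itself equatorial in the half‑chair, so the C3–I bond lies antiperiplanar to the C4–C4a bond; the ipso carbon of ring C, flanked by two oxygen‑bearing carbons, bridges to C3 as a phenonium ion and completes a 1,2‑shift with inversion at C3 as iodobenzene leaves, and the methoxy‑oxocarbenium ion left at the old C4 takes up methanol to give the dimethyl acetal. The closest known reaction type is the ring contraction of 1,2‑dihydronaphthalenes and 2H‑chromenes to indane and 2,3‑dihydrobenzofuran acetals by PhI(OH)OTs or Tl(NO3)3 in methanol. The dihydrofuran ring is closed not by cyclisation of an open chain but by contraction of the pyran ring: 3‑exo‑tet attack of the arene ipso carbon on C3 forms the C3–C3a bond and the old C4–C4a bond breaks. The new C3 stereocentre is controlled by the C2 stereocentre, since anti addition of iodine followed by invertive migration puts the acetal carbon trans to ring A, which is also the more stable arrangement. The step needs addition to the alkene to outrun hydride abstraction from C2 (flavylium formation) and needs aryl migration to beat methoxy participation or a shift of ring A; the nucleophilic alkene, cold methanol, the high migratory aptitude of ring C and the equatorial C–I bond enforced by the C2 aryl group are expected to secure this.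

Step 9
Reactants: 14 acetal
Product: 15 aldehyde (2S,3S)‑2‑(2,4‑dimethoxyphenyl)‑4‑methoxy‑6‑[2‑(4‑methoxyphenyl)ethyl]‑2,3‑dihydro‑1‑benzofuran‑3‑carbaldehyde (2,3‑trans)
Conditions: aqueous oxalic acid, THF, rt; crude product taken on at once
Reagents that add atoms: water, O
Why: Acid‑catalysed acetal hydrolysis through the methoxy‑oxocarbenium ion; the weak acid is chosen so that the 2,4‑dimethoxybenzylic C2–O1 bond does not ionise, and C3 stays in the preferred trans arrangement even if the aldehyde enolises.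

Step 10
Reactants: 15 aldehyde
Product: 16 acid (2S,3S)‑2‑(2,4‑dimethoxyphenyl)‑4‑methoxy‑6‑[2‑(4‑methoxyphenyl)ethyl]‑2,3‑dihydro‑1‑benzofuran‑3‑carboxylic acid (2,3‑trans)
Conditions: NaClO2, NaH2PO4, 2‑methyl‑2‑butene (large excess), t‑BuOH/H2O, 0 °C to rt
Reagents that add atoms: sodium chlorite, [Na+].[O-]Cl=O
Why: Pinnick oxidation, in which chlorous acid adds to the aldehyde and fragments to the acid and HOCl, which the alkene scavenges before it can chlorinate the electron‑rich rings; the buffered, slightly acidic medium avoids base‑induced beta‑elimination of the aryloxy group.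

Step 11
Reactants: 16 acid
Product: 17 redox‑active ester 1,3‑dioxoisoindolin‑2‑yl (2S,3S)‑2‑(2,4‑dimethoxyphenyl)‑4‑methoxy‑6‑[2‑(4‑methoxyphenyl)ethyl]‑2,3‑dihydro‑1‑benzofuran‑3‑carboxylate
Conditions: N‑hydroxyphthalimide, N,N'‑diisopropylcarbodiimide, CH2Cl2, 0 °C to rt, no DMAP
Reagents that add atoms: N‑hydroxyphthalimide, O=C1c2ccccc2C(=O)N1O
Why: Carbodiimide‑mediated esterification gives the N‑acyloxyphthalimide; leaving out the amine catalyst limits deprotonation at C3 and E1cB opening of the dihydrofuran.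

Step 12
Reactants: 18 1‑bromo‑3,5‑dimethoxybenzene
Product: 20 (3,5‑dimethoxyphenyl)zinc chloride (titrated THF solution), via arylmagnesium bromide 19 (not isolated)
Conditions: Mg turnings, LiCl, THF, rt; then ZnCl2 in THF, 0 °C to rt
Reagents that add atoms: zinc chloride, Cl[Zn]Cl
Why: Magnesium insertion into the aryl bromide assisted by LiCl, followed by transmetalation with ZnCl2, is the standard preparation of an arylzinc reagent for Negishi coupling.

Step 13
Reactants: 17 redox‑active ester; 20 (3,5‑dimethoxyphenyl)zinc chloride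
Product: 21 hexamethyl ether (2S,3S)‑2‑(2,4‑dimethoxyphenyl)‑3‑(3,5‑dimethoxyphenyl)‑4‑methoxy‑6‑[2‑(4‑methoxyphenyl)ethyl]‑2,3‑dihydro‑1‑benzofuran (2,3‑trans)
Conditions: 20 (3 equiv), NiCl2·glyme (20 mol%), 4,4'‑di‑tert‑butyl‑2,2'‑bipyridine (40 mol%), THF/DMF, rt
Reagents that add atoms: none
Why: Nickel‑catalysed decarboxylative Negishi coupling of a redox‑active ester, in which single‑electron reduction by low‑valent nickel releases CO2 and the benzylic C3 radical, which is captured by the aryl–nickel species on the face anti to the C2 aryl group, so reductive elimination resets C3 trans to ring A under control of C2.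

Step 14
Reactants: 21 hexamethyl ether
Product: 22 target 4‑[(2S,3S)‑3‑(3,5‑dihydroxyphenyl)‑4‑hydroxy‑6‑[2‑(4‑hydroxyphenyl)ethyl]‑2,3‑dihydro‑1‑benzofuran‑2‑yl]benzene‑1,3‑diol
Conditions: BBr3 (excess), CH2Cl2, −78 °C to rt; MeOH then water
Reagents that add atoms: none
Why: Lewis‑acid ether cleavage of all six aryl methyl ethers by bromide attack on the O‑methyl groups of the boron complexes; C3 bears no acidic hydrogen, so even reversible ionisation of the C2–O1 bond should return the more stable trans isomer and not the enantiomer.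

**Compound list**

1 | resveratrol trimethyl ether, (E)‑1,3‑dimethoxy‑5‑[2‑(4‑methoxyphenyl)ethenyl]benzene | COc1ccc(/C=C/c2cc(OC)cc(OC)c2)cc1 | starting material
2 | 1,3‑dimethoxy‑5‑[2‑(4‑methoxyphenyl)ethyl]benzene | COc1ccc(CCc2cc(OC)cc(OC)c2)cc1 | intermediate
3 | {2,6‑dimethoxy‑4‑[2‑(4‑methoxyphenyl)ethyl]phenyl}lithium (not isolated) | [Li]c1c(OC)cc(CCc2ccc(OC)cc2)cc1OC | intermediate
4 | lithium 1‑{2,6‑dimethoxy‑4‑[2‑(4‑methoxyphenyl)ethyl]phenyl}‑1‑[methoxy(methyl)amino]ethan‑1‑olate (not isolated) | COc1ccc(CCc2cc(OC)c(C(C)(O[Li])N(C)OC)c(OC)c2)cc1 | intermediate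
5 | 1‑{2,6‑dimethoxy‑4‑[2‑(4‑methoxyphenyl)ethyl]phenyl}ethan‑1‑one | COc1ccc(CCc2cc(OC)c(C(C)=O)c(OC)c2)cc1 | intermediate
6 | 1‑{2‑hydroxy‑6‑methoxy‑4‑[2‑(4‑methoxyphenyl)ethyl]phenyl}ethan‑1‑one | COc1ccc(CCc2cc(O)c(C(C)=O)c(OC)c2)cc1 | intermediate
7 | (E)‑3‑(dimethylamino)‑1‑{2‑hydroxy‑6‑methoxy‑4‑[2‑(4‑methoxyphenyl)ethyl]phenyl}prop‑2‑en‑1‑one (not isolated) | COc1ccc(CCc2cc(O)c(C(=O)/C=C/N(C)C)c(OC)c2)cc1 | intermediate
8 | 5‑methoxy‑7‑[2‑(4‑methoxyphenyl)ethyl]‑4H‑chromen‑4‑one | COc1ccc(CCc2cc(OC)c3c(c2)OC=CC3=O)cc1 | intermediate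
9 | 2,4‑dimethoxyphenylboronic acid | COc1ccc(B(O)O)c(OC)c1 | starting material
10 | (2S)‑2‑(2,4‑dimethoxyphenyl)‑5‑methoxy‑7‑[2‑(4‑methoxyphenyl)ethyl]‑2,3‑dihydro‑4H‑chromen‑4‑one | COc1ccc(CCc2cc(OC)c3c(c2)O[C@H](c2ccc(OC)cc2OC)CC3=O)cc1 | intermediate
11 | (2S,4S)‑2‑(2,4‑dimethoxyphenyl)‑5‑methoxy‑7‑[2‑(4‑methoxyphenyl)ethyl]‑3,4‑dihydro‑2H‑chromen‑4‑ol (2,4‑cis) | COc1ccc(CCc2cc(OC)c3c(c2)O[C@H](c2ccc(OC)cc2OC)C[C@@H]3O)cc1 | intermediate
12 | (2S)‑2‑(2,4‑dimethoxyphenyl)‑5‑methoxy‑7‑[2‑(4‑methoxyphenyl)ethyl]‑2H‑chromene | COc1ccc(CCc2cc(OC)c3c(c2)O[C@H](c2ccc(OC)cc2OC)C=C3)cc1 | intermediate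
13 | 2‑(2,4‑dimethoxyphenyl)‑4,5‑dimethoxy‑7‑[2‑(4‑methoxyphenyl)ethyl]‑3‑[phenyl(tosyloxy)‑λ3‑iodanyl]chromane, iodine trans to the C2 aryl group, C4 methoxy trans to iodine, C2 as in 12 (not isolated) | COc1ccc(CCc2cc(OC)c3c(c2)O[C@H](c2ccc(OC)cc2OC)[C@@H](I(c2ccccc2)OS(=O)(=O)c2ccc(C)cc2)[C@@H]3OC)cc1 | intermediate
14 | (2S,3S)‑2‑(2,4‑dimethoxyphenyl)‑3‑(dimethoxymethyl)‑4‑methoxy‑6‑[2‑(4‑methoxyphenyl)ethyl]‑2,3‑dihydro‑1‑benzofuran (2,3‑trans) | COc1ccc(CCc2cc(OC)c3c(c2)O[C@H](c2ccc(OC)cc2OC)[C@H]3C(OC)OC)cc1 | intermediate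
15 | (2S,3S)‑2‑(2,4‑dimethoxyphenyl)‑4‑methoxy‑6‑[2‑(4‑methoxyphenyl)ethyl]‑2,3‑dihydro‑1‑benzofuran‑3‑carbaldehyde (2,3‑trans) | COc1ccc(CCc2cc(OC)c3c(c2)O[C@H](c2ccc(OC)cc2OC)[C@H]3C=O)cc1 | intermediate
16 | (2S,3S)‑2‑(2,4‑dimethoxyphenyl)‑4‑methoxy‑6‑[2‑(4‑methoxyphenyl)ethyl]‑2,3‑dihydro‑1‑benzofuran‑3‑carboxylic acid (2,3‑trans) | COc1ccc(CCc2cc(OC)c3c(c2)O[C@H](c2ccc(OC)cc2OC)[C@H]3C(=O)O)cc1 | intermediate
17 | 1,3‑dioxoisoindolin‑2‑yl (2S,3S)‑2‑(2,4‑dimethoxyphenyl)‑4‑methoxy‑6‑[2‑(4‑methoxyphenyl)ethyl]‑2,3‑dihydro‑1‑benzofuran‑3‑carboxylate | COc1ccc(CCc2cc(OC)c3c(c2)O[C@H](c2ccc(OC)cc2OC)[C@H]3C(=O)ON2C(=O)c4ccccc4C2=O)cc1 | intermediate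
18 | 1‑bromo‑3,5‑dimethoxybenzene | COc1cc(Br)cc(OC)c1 | starting material
19 | (3,5‑dimethoxyphenyl)magnesium bromide (not isolated) | COc1cc([Mg]Br)cc(OC)c1 | intermediate
20 | (3,5‑dimethoxyphenyl)zinc chloride | COc1cc([Zn]Cl)cc(OC)c1 | intermediate
21 | (2S,3S)‑2‑(2,4‑dimethoxyphenyl)‑3‑(3,5‑dimethoxyphenyl)‑4‑methoxy‑6‑[2‑(4‑methoxyphenyl)ethyl]‑2,3‑dihydro‑1‑benzofuran (2,3‑trans) | COc1ccc(CCc2cc(OC)c3c(c2)O[C@H](c2ccc(OC)cc2OC)[C@H]3c2cc(OC)cc(OC)c2)cc1 | intermediate
22 | 4‑[(2S,3S)‑3‑(3,5‑dihydroxyphenyl)‑4‑hydroxy‑6‑[2‑(4‑hydroxyphenyl)ethyl]‑2,3‑dihydro‑1‑benzofuran‑2‑yl]benzene‑1,3‑diol (2,3‑trans) | Oc1ccc(CCc2cc(O)c3c(c2)O[C@H](c2ccc(O)cc2O)[C@H]3c2cc(O)cc(O)c2)cc1 | target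

**Step count and risks**

Total step count: 14. Longest linear sequence: 13 steps (steps 1 to 11, 13 and 14, from 1 to 22); step 12 is a one‑step side branch.

Steps most likely to fail:

Step 8 (ring contraction). What may go wrong: hydride abstraction at C2 leading to a flavylium salt; replacement of iodine by methanol with participation of the C4 methoxy group in place of aryl migration; erosion of the C2 configuration by reversible C2–O1 ionisation in the sulfonic acid released by the reagent. The fallback separates addition from migration and replaces the hypervalent iodine leaving group by a bromide activated with silver. It sets out from chromene 12: NBS in methanol at −40 °C should add bromine at C3 anti to the C2 aryl group and methanol at C4 to give the trans,trans‑3‑bromo‑4‑methoxyflavan F1. AgBF4 with 2,6‑di‑tert‑butylpyridine in methanol should then abstract bromide from the equatorial C3–Br bond with the same antiperiplanar shift of ring C, and the route is rejoined at acetal 14.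

Step 13 (decarboxylative arylation). What may go wrong: beta‑elimination of the aryloxy group from the C3 radical or the C3–nickel species, which opens the dihydrofuran to a stilbene phenol; dimerisation of the stabilised benzylic radical; incomplete facial selectivity at C3. The fallback does not couple ring B but builds it around the aldehyde carbon, so no C3 radical or organometallic is involved. It sets out from aldehyde 15: Wittig reaction with 1‑(triphenylphosphoranylidene)propan‑2‑one (toluene, 60 °C) should give the (E)‑enone F2. Michael addition of preformed sodium dimethyl malonate and Claisen ring closure (NaOMe, MeOH, reflux) should give the cyclic keto ester F3. Saponification and decarboxylation (aqueous NaOH, then HCl, warm) should give the 5‑substituted cyclohexane‑1,3‑dione F4. Aromatisation with iodine in methanol at reflux should then form the 3,5‑dimethoxyphenyl ring, and the route is rejoined at hexamethyl ether 21.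

Step 5 (asymmetric conjugate addition). What may go wrong: protodeboronation of the ortho‑substituted, electron‑rich boronic acid outpacing insertion into the weakly electrophilic 5‑methoxychromone; loss of enantiopurity by retro‑oxa‑Michael opening of the flavanone. The fallback forms the C2–ring A bond without a boronic acid and obtains the stereocentre by kinetic resolution. It sets out from hydroxyacetophenone 6: Claisen–Schmidt condensation with 2,4‑dimethoxybenzaldehyde (KOH, EtOH) should give the chalcone F5, and oxa‑Michael ring closure (NaOAc, EtOH, reflux) the racemic flavanone F6. Asymmetric transfer hydrogenation with RuCl(p‑cymene)[(S,S)‑TsDPEN] in HCO2H/Et3N should reduce the (2S) enantiomer faster to the cis alcohol and leave the (2R)‑flavanone F7 behind. After chromatographic separation the route is rejoined at flavan‑4‑ol 11.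

**Further compounds**

F1 | step 8 | 3‑bromo‑2‑(2,4‑dimethoxyphenyl)‑4,5‑dimethoxy‑7‑[2‑(4‑methoxyphenyl)ethyl]chromane, bromine trans to the C2 aryl group, C4 methoxy trans to bromine, C2 as in 12 | COc1ccc(CCc2cc(OC)c3c(c2)O[C@H](c2ccc(OC)cc2OC)[C@@H](Br)[C@@H]3OC)cc1
F2 | step 13 | (E)‑4‑[(2S,3S)‑2‑(2,4‑dimethoxyphenyl)‑4‑methoxy‑6‑[2‑(4‑methoxyphenyl)ethyl]‑2,3‑dihydro‑1‑benzofuran‑3‑yl]but‑3‑en‑2‑one | COc1ccc(CCc2cc(OC)c3c(c2)O[C@H](c2ccc(OC)cc2OC)[C@H]3/C=C/C(C)=O)cc1
F3 | step 13 | methyl 6‑[(2S,3S)‑2‑(2,4‑dimethoxyphenyl)‑4‑methoxy‑6‑[2‑(4‑methoxyphenyl)ethyl]‑2,3‑dihydro‑1‑benzofuran‑3‑yl]‑2,4‑dioxocyclohexane‑1‑carboxylate (ring stereocentres unassigned) | COc1ccc(CCc2cc(OC)c3c(c2)O[C@H](c2ccc(OC)cc2OC)[C@H]3C2CC(=O)CC(=O)C2C(=O)OC)cc1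
F4 | step 13 | 5‑[(2S,3S)‑2‑(2,4‑dimethoxyphenyl)‑4‑methoxy‑6‑[2‑(4‑methoxyphenyl)ethyl]‑2,3‑dihydro‑1‑benzofuran‑3‑yl]cyclohexane‑1,3‑dione | COc1ccc(CCc2cc(OC)c3c(c2)O[C@H](c2ccc(OC)cc2OC)[C@H]3C2CC(=O)CC(=O)C2)cc1
F5 | step 5 | (E)‑3‑(2,4‑dimethoxyphenyl)‑1‑{2‑hydroxy‑6‑methoxy‑4‑[2‑(4‑methoxyphenyl)ethyl]phenyl}prop‑2‑en‑1‑one | COc1ccc(CCc2cc(O)c(C(=O)/C=C/c3ccc(OC)cc3OC)c(OC)c2)cc1
F6 | step 5 | racemic 2‑(2,4‑dimethoxyphenyl)‑5‑methoxy‑7‑[2‑(4‑methoxyphenyl)ethyl]‑2,3‑dihydro‑4H‑chromen‑4‑one | COc1ccc(CCc2cc(OC)c3c(c2)OC(c2ccc(OC)cc2OC)CC3=O)cc1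
F7 | step 5 | (2R)‑2‑(2,4‑dimethoxyphenyl)‑5‑methoxy‑7‑[2‑(4‑methoxyphenyl)ethyl]‑2,3‑dihydro‑4H‑chromen‑4‑one | COc1ccc(CCc2cc(OC)c3c(c2)O[C@@H](c2ccc(OC)cc2OC)CC3=O)cc1
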